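**Retrosynthetic overview**
1. Target 20 ⇐ fluoride desilylation ⇐ Z-selective enyne cross-metathesis on the vinyl group of bromo-oxocene 15.
2. The oxocene (the only ring, closed late) ⇐ C13–O bond: 8-endo bromoetherification of acyclic hydroxy triene 14 (O7 onto C12=C13), which sets C12–Br and C13–O together.
3. 14 ⇐ C5–C6 bond by (Z)-γ-chloroallylboration (C5–Cl, C6–OH) of an aldehyde whose C7–O comes from proline-catalysed α-aminoxylation of aldehyde 9.
4. 9 ⇐ C7–C8 alkylation of an acetaldehyde azaenolate with allylic bromide 6 ⇐ propargyl alcohol + (E)-1-bromopent-2-ene; the chain-cis chloroalkene comes from syn-borylcupration then chlorodeboronation.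

Assumption: the target is taken exactly as the given SMILES, i.e. (3Z,5S,6S,7R,9E,12S,13R); solvents, catalysts and common reagents are bought, and the enyne partner 18 is made in one step.

Step 1
Reactants: 1 prop-2-yn-1-ol; 2 (E)-1-bromopent-2-ene
Product: 3 (E)-oct-5-en-2-yn-1-ol
Conditions: EtMgBr (2.2 equiv), THF, 0 °C; CuCl (10 mol%), then 2, 0 → 45 °C; aq. NH4Cl
Reagents that add atoms: none
Why: Copper-catalysed SN2 allylation of the alkynyl Grignard (dianion of propargyl alcohol) with a primary allylic bromide gives the skipped enynol with the E-olefin retained; no stereocentre is formed.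

Step 2
Reactants: 3 (E)-oct-5-en-2-yn-1-ol
Product: 4 (2Z,5E)-3-(4,4,5,5-tetramethyl-1,3,2-dioxaborolan-2-yl)octa-2,5-dien-1-ol
Conditions: B2pin2 (1.1 equiv), CuCl (5 mol%), PCy3 (6 mol%), NaOtBu (10 mol%), MeOH (2 equiv), toluene, rt
Reagents that add atoms: bis(pinacolato)diboron B1(OC(C)(C)C(C)(C)O1)B1OC(C)(C)C(C)(C)O1
Why: Copper-catalysed borylcupration/protonation (formal hydroboration) of an internal propargylic alcohol: the inductively withdrawing CH2OH puts copper on the near and boron on the far alkyne carbon, and syn addition fixes the chain-cis geometry (the minor regioisomer is removed by chromatography).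

Step 3
Reactants: 4 (2Z,5E)-3-(4,4,5,5-tetramethyl-1,3,2-dioxaborolan-2-yl)octa-2,5-dien-1-ol
Product: 5 (2E,5E)-3-chloroocta-2,5-dien-1-ol
Conditions: CuCl2 (3 equiv), MeOH/H2O 1:1, 70 °C
Reagents that add atoms: copper dichloride Cl[Cu]Cl
Why: Stereoretentive copper-mediated chlorodeboronation of the alkenyl boronate turns C–B into C–Cl, so H and Cl end up cis (chain-cis chloroalkene, E by CIP) as the eight-membered ring later requires.

Step 4
Reactants: 5 (2E,5E)-3-chloroocta-2,5-dien-1-ol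
Product: 6 (2E,5E)-1-bromo-3-chloroocta-2,5-diene
Conditions: CBr4 (1.2 equiv), PPh3 (1.25 equiv), CH2Cl2, 0 °C
Reagents that add atoms: tetrabromomethane BrC(Br)(Br)Br
Why: Appel bromination of a primary allylic alcohol proceeds by SN2 at the unhindered carbon, and the chlorine-bearing alkene terminus disfavours allylic transposition.

Step 5
Reactants: 6 (2E,5E)-1-bromo-3-chloroocta-2,5-diene; 7 acetaldehyde N,N-dimethylhydrazone
Product: 9 (4E,7E)-5-chlorodeca-4,7-dienal, via dimethylhydrazone 8 (not isolated)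
Conditions: 7, LiN(iPr)2, THF, 0 °C; 6, −78 → 0 °C; then aq. (CO2H)2/Et2O, rt
Reagents that add atoms: water O
Why: Corey–Enders azaenolate alkylation (acetaldehyde enolate equivalent) with the primary allylic bromide forms C7–C8, and mild two-phase hydrazone hydrolysis releases a γ,δ-unsaturated aldehyde that cannot move into conjugation.

Step 6
Reactants: 9 (4E,7E)-5-chlorodeca-4,7-dienal
Product: 12 (3S,4S,5R,7E,10E)-3,8-dichloro-5-[(phenylamino)oxy]trideca-1,7,10-trien-4-ol, via aminoxy aldehyde 10 (not isolated), via borinate ester 11 (not isolated)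
Conditions: PhNO (0.95 equiv), L-proline (10 mol%), CH2Cl2, 0 °C; cannulate into (Z)-ClCH=CHCH2B(Ipc)2 [allyl chloride, LiN(c-C6H11)2, (+)-Ipc2BOMe from (−)-α-pinene, BF3·OEt2, Et2O, −95 °C]; −95 → −78 °C; HOCH2CH2NH2
Reagents that add atoms: nitrosobenzene O=Nc1ccccc1; allyl chloride C=CCCl
Why: Proline enamine catalysis (organocatalytic α-aminoxylation, acid-directed delivery of the nitroso oxygen) sets C7 as R, and the labile aldehyde is trapped at once by (Z)-γ-chloroallylboration through a chair transition state (Z reagent gives the 5,6-syn chlorohydrin; the Ipc groups direct attack to the Re face of C6, giving 5S,6S against the substrate's Felkin preference).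

Step 7
Reactants: 12 (3S,4S,5R,7E,10E)-3,8-dichloro-5-[(phenylamino)oxy]trideca-1,7,10-trien-4-ol
Product: 13 N-{[(3S,4S,5R,7E,10E)-3,8-dichloro-4-[(triethylsilyl)oxy]trideca-1,7,10-trien-5-yl]oxy}aniline
Conditions: Et3SiOTf (1.3 equiv), 2,6-lutidine, CH2Cl2, −78 °C
Reagents that add atoms: triethylsilyl trifluoromethanesulfonate CC[Si](CC)(CC)OS(=O)(=O)C(F)(F)F
Why: Silylation of the C6 hydroxyl masks it so that only O7 can act as nucleophile in the ring closure, and it prevents chlorohydrin-to-epoxide closure later.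

Step 8
Reactants: 13 N-{[(3S,4S,5R,7E,10E)-3,8-dichloro-4-[(triethylsilyl)oxy]trideca-1,7,10-trien-5-yl]oxy}aniline
Product: 14 (3S,4S,5R,7E,10E)-3,8-dichloro-4-[(triethylsilyl)oxy]trideca-1,7,10-trien-5-ol
Conditions: CuSO4·5H2O (0.3 equiv), MeOH, 0 °C → rt
Reagents that add atoms: none
Why: Copper-catalysed N–O cleavage of the anilinooxy group frees the C7 hydroxyl without touching the olefins, the allylic chloride or the C7 configuration.

Step 9
Reactants: 14 (3S,4S,5R,7E,10E)-3,8-dichloro-4-[(triethylsilyl)oxy]trideca-1,7,10-trien-5-ol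
Product: 15 (2R,3S,5E,8R)-3-bromo-5-chloro-8-[(1S,2S)-2-chloro-1-[(triethylsilyl)oxy]but-3-en-1-yl]-2-ethyl-3,4,7,8-tetrahydro-2H-oxocine
Conditions: NBS (1.05 equiv), Ph3P=S (10 mol%), CH2Cl2/(CF3)2CHOH 9:1, 4 Å MS, −40 °C, 2 mM (slow addition of 14)
Reagents that add atoms: N-bromosuccinimide O=C1CCC(=O)N1Br
Why: Proposed new method: Lewis-base-catalysed 8-endo bromoetherification of an acyclic hydroxy 1,4-diene — Ph3P=S and NBS give [Ph3P=S–Br]+ succinimidate, which transfers Br+ reversibly to the only electron-rich olefin (E-C12=C13; the chloroalkene and the vinyl group next to C–Cl are deactivated); the fluoroalcohol stabilises the bromiranium ion and the ring-cis chloroalkene folds the chain (as the Z-olefin does in laurediols), so O7 opens the bromiranium anti at C13, the carbon remote from the electron-withdrawing chloroalkenyl group (8-endo over 7-exo), with succinimidate taking the proton; anti addition to the E-olefin fixes the trans C12–Br/C13–Et relation, and the C7 centre selects the olefin face through a boat-chair transition state with both α-substituents pseudo-equatorial, giving the 7,13-cis ether with 12S,13R; the closest known reaction types are Lewis-base-catalysed bromocycloetherification to 5- and 6-membered ethers and the haloperoxidase-mediated 8-endo cyclisation of laurediols.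

Step 10
Reactants: 16 bromoethene; 17 ethynyltriisopropylsilane
Product: 18 (but-3-en-1-yn-1-yl)triisopropylsilane
Conditions: PdCl2(PPh3)2 (2 mol%), CuI (4 mol%), Et2NH, THF, 0 °C → rt
Reagents that add atoms: none
Why: Sonogashira coupling of a vinyl bromide with a terminal silylalkyne gives the conjugated enyne partner.

Step 11
Reactants: 15 (2R,3S,5E,8R)-3-bromo-5-chloro-8-[(1S,2S)-2-chloro-1-[(triethylsilyl)oxy]but-3-en-1-yl]-2-ethyl-3,4,7,8-tetrahydro-2H-oxocine; 18 (but-3-en-1-yn-1-yl)triisopropylsilane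
Product: 19 (2R,3S,5E,8R)-3-bromo-5-chloro-8-[(1S,2S,3Z)-2-chloro-1-[(triethylsilyl)oxy]-6-(triisopropylsilyl)hex-3-en-5-yn-1-yl]-2-ethyl-3,4,7,8-tetrahydro-2H-oxocine
Conditions: 18 (4 equiv), second-generation Grubbs catalyst RuCl2(H2IMes)(PCy3)(=CHPh) (10 mol%), CH2Cl2, 40 °C
Reagents that add atoms: none
Why: Z-selective enyne cross-metathesis: the ruthenium alkynyl-carbene formed from the conjugated enyne couples with the terminal olefin to give the Z-enyne kinetically, while the trisubstituted ring chloroalkene is inert to the catalyst.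

Step 12
Reactants: 19 (2R,3S,5E,8R)-3-bromo-5-chloro-8-[(1S,2S,3Z)-2-chloro-1-[(triethylsilyl)oxy]-6-(triisopropylsilyl)hex-3-en-5-yn-1-yl]-2-ethyl-3,4,7,8-tetrahydro-2H-oxocine
Product: 20 (3Z,5S,6S,7R,9E,12S,13R)-12-bromo-5,10-dichloro-7,13-epoxypentadeca-3,9-dien-1-yn-6-ol
Conditions: Bu4NF (2.5 equiv), AcOH (2.5 equiv), THF, 0 °C
Reagents that add atoms: none
Why: Fluoride desilylation removes the O-triethylsilyl and C-triisopropylsilyl groups together, and the acetic acid buffer prevents the C6 alkoxide from displacing the C5 chloride to an epoxide.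

**Compound list**
1 | prop-2-yn-1-ol | C#CCO | starting material
2 | (E)-1-bromopent-2-ene | CC/C=C/CBr | starting material
3 | (E)-oct-5-en-2-yn-1-ol | OCC#CC/C=C/CC | intermediate
4 | (2Z,5E)-3-(4,4,5,5-tetramethyl-1,3,2-dioxaborolan-2-yl)octa-2,5-dien-1-ol | OC/C=C(/B1OC(C)(C)C(C)(C)O1)C/C=C/CC | intermediate
5 | (2E,5E)-3-chloroocta-2,5-dien-1-ol | OC/C=C(/Cl)C/C=C/CC | intermediate
6 | (2E,5E)-1-bromo-3-chloroocta-2,5-diene | BrC/C=C(/Cl)C/C=C/CC | intermediate
7 | acetaldehyde N,N-dimethylhydrazone | C/C=N/N(C)C | starting material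
8 | (4E,7E)-5-chlorodeca-4,7-dienal N,N-dimethylhydrazone | CN(C)/N=C/CC/C=C(/Cl)C/C=C/CC | intermediate
9 | (4E,7E)-5-chlorodeca-4,7-dienal | O=CCC/C=C(/Cl)C/C=C/CC | intermediate
10 | (2R,4E,7E)-5-chloro-2-[(phenylamino)oxy]deca-4,7-dienal | O=C[C@H](ONc1ccccc1)C/C=C(/Cl)C/C=C/CC | intermediate
11 | (3S,4S,5R,7E,10E)-3,8-dichloro-5-[(phenylamino)oxy]trideca-1,7,10-trien-4-yl diisopinocampheylborinate (Ipc from (−)-α-pinene) | C=C[C@H](Cl)[C@@H](OB([C@H]1C[C@H]2C[C@@H]([C@@H]1C)C2(C)C)[C@H]1C[C@H]2C[C@@H]([C@@H]1C)C2(C)C)[C@H](ONc1ccccc1)C/C=C(/Cl)C/C=C/CC | intermediate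
12 | (3S,4S,5R,7E,10E)-3,8-dichloro-5-[(phenylamino)oxy]trideca-1,7,10-trien-4-ol | C=C[C@H](Cl)[C@@H](O)[C@H](ONc1ccccc1)C/C=C(/Cl)C/C=C/CC | intermediate
13 | N-{[(3S,4S,5R,7E,10E)-3,8-dichloro-4-[(triethylsilyl)oxy]trideca-1,7,10-trien-5-yl]oxy}aniline | C=C[C@H](Cl)[C@@H](O[Si](CC)(CC)CC)[C@H](ONc1ccccc1)C/C=C(/Cl)C/C=C/CC | intermediate
14 | (3S,4S,5R,7E,10E)-3,8-dichloro-4-[(triethylsilyl)oxy]trideca-1,7,10-trien-5-ol | C=C[C@H](Cl)[C@@H](O[Si](CC)(CC)CC)[C@H](O)C/C=C(/Cl)C/C=C/CC | intermediate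
15 | (2R,3S,5E,8R)-3-bromo-5-chloro-8-[(1S,2S)-2-chloro-1-[(triethylsilyl)oxy]but-3-en-1-yl]-2-ethyl-3,4,7,8-tetrahydro-2H-oxocine (ring-cis olefin) | C=C[C@H](Cl)[C@@H](O[Si](CC)(CC)CC)[C@H]1C/C=C(/Cl)C[C@H](Br)[C@@H](CC)O1 | intermediate
16 | bromoethene | C=CBr | starting material
17 | ethynyltriisopropylsilane | C#C[Si](C(C)C)(C(C)C)C(C)C | starting material
18 | (but-3-en-1-yn-1-yl)triisopropylsilane | C=CC#C[Si](C(C)C)(C(C)C)C(C)C | intermediate
19 | (2R,3S,5E,8R)-3-bromo-5-chloro-8-[(1S,2S,3Z)-2-chloro-1-[(triethylsilyl)oxy]-6-(triisopropylsilyl)hex-3-en-5-yn-1-yl]-2-ethyl-3,4,7,8-tetrahydro-2H-oxocine | CC(C)[Si](C(C)C)(C(C)C)C#C/C=C\[C@H](Cl)[C@@H](O[Si](CC)(CC)CC)[C@H]1C/C=C(/Cl)C[C@H](Br)[C@@H](CC)O1 | intermediate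
20 | (3Z,5S,6S,7R,9E,12S,13R)-12-bromo-5,10-dichloro-7,13-epoxypentadeca-3,9-dien-1-yn-6-ol | C#C/C=C\[C@H](Cl)[C@@H](O)[C@H]1C/C=C(/Cl)C[C@H](Br)[C@@H](CC)O1 | target

**Step count**
Total: 12 steps. Longest linear sequence: 11 steps (steps 1–9, 11, 12, from prop-2-yn-1-ol); step 10 is a one-step side branch.

**Three steps most likely to fail**

Step 9 (the proposed new 8-endo bromoetherification). The risks are 7-exo closure, attack on the wrong olefin face, and slow medium-ring formation. The fallback sets out from 14 and comes back at 15. It replaces the bromonium route by epoxide-opening etherification, followed by introduction of bromide by substitution, all known reaction types. Shi epoxidation of 14 with the L-fructose-derived ketone (Oxone 2KHSO5·KHSO4·K2SO4, K2CO3 buffer, MeCN/dimethoxymethane, 0 °C) acts only on the E-disubstituted olefin and gives (3S,4S,5R,7E)-3,8-dichloro-9-[(2S,3S)-3-ethyloxiran-2-yl]-4-[(triethylsilyl)oxy]nona-1,7-dien-5-ol F7. Lewis-acid-promoted intramolecular epoxide opening (BF3·OEt2, CH2Cl2, −78 °C) by O7 at C13, with inversion there, gives (2R,3S,5E,8R)-5-chloro-8-[(1S,2S)-2-chloro-1-[(triethylsilyl)oxy]but-3-en-1-yl]-2-ethyl-3,4,7,8-tetrahydro-2H-oxocin-3-ol F8; any 7-exo isomer is separated here. Because direct bromination would invert C12 to the wrong epimer, the alcohol is first inverted by Mitsunobu reaction (4-nitrobenzoic acid, PPh3, diisopropyl azodicarboxylate) to (2R,3R,5E,8R)-5-chloro-8-[(1S,2S)-2-chloro-1-[(triethylsilyl)oxy]but-3-en-1-yl]-2-ethyl-3,4,7,8-tetrahydro-2H-oxocin-3-yl 4-nitrobenzoate F9. Methanolysis (K2CO3, MeOH, 0 °C) gives (2R,3R,5E,8R)-5-chloro-8-[(1S,2S)-2-chloro-1-[(triethylsilyl)oxy]but-3-en-1-yl]-2-ethyl-3,4,7,8-tetrahydro-2H-oxocin-3-ol F10. Bromination with inversion (CBr4, (n-C8H17)3P, toluene, 70 °C) then gives 15.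

Step 6 (one-pot α-aminoxylation and chloroallylboration). The α-aminoxy aldehyde is labile, and the allylboration is a mismatched case in which the reagent must override the Felkin preference. The fallback sets out from 6 and comes back at 14. It sets C7 by auxiliary-controlled glycolate alkylation, giving a stable, isolable α-alkoxy aldehyde for the allylboration; the mismatched pairing remains, so minor diastereomers are removed by chromatography. (S)-4-Benzyloxazolidin-2-one is acylated (n-BuLi, (4-methoxybenzyloxy)acetyl chloride, THF, −78 °C) to (S)-4-benzyl-3-{2-[(4-methoxybenzyl)oxy]acetyl}oxazolidin-2-one F1. Its sodium enolate (NaN(SiMe3)2, THF, −78 → −45 °C) is alkylated by 6 on the face away from the benzyl group to give (S)-4-benzyl-3-[(2R,4E,7E)-5-chloro-2-[(4-methoxybenzyl)oxy]deca-4,7-dienoyl]oxazolidin-2-one F2. Reduction with LiBH4 (THF/MeOH, 0 °C) gives (2R,4E,7E)-5-chloro-2-[(4-methoxybenzyl)oxy]deca-4,7-dien-1-ol F3, and Dess–Martin oxidation gives (2R,4E,7E)-5-chloro-2-[(4-methoxybenzyl)oxy]deca-4,7-dienal F4. The same (Z)-γ-chloroallylborane as in step 6 converts F4 into (3S,4S,5R,7E,10E)-3,8-dichloro-5-[(4-methoxybenzyl)oxy]trideca-1,7,10-trien-4-ol F5. Silylation (Et3SiOTf, 2,6-lutidine) gives triethyl{[(3S,4S,5R,7E,10E)-3,8-dichloro-5-[(4-methoxybenzyl)oxy]trideca-1,7,10-trien-4-yl]oxy}silane F6, and oxidative removal of the 4-methoxybenzyl group (2,3-dichloro-5,6-dicyano-1,4-benzoquinone, CH2Cl2/pH 7 buffer, 0 °C) gives 14.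

Step 11 (enyne cross-metathesis on a hindered olefin flanked by C–Cl and a silyl ether). The risks are low conversion and incomplete Z selectivity. The fallback sets out from 15 and comes back at 19. It builds the Z-enyne by oxidative cleavage, Z-selective iodo-olefination and cross-coupling. Ozonolysis of the terminal vinyl group (O3, CH2Cl2/MeOH, −78 °C, then Me2S; the electron-poor ring chloroalkene reacts much more slowly) gives (2R,3S)-3-[(2R,4E,7S,8R)-7-bromo-5-chloro-8-ethyl-3,6,7,8-tetrahydro-2H-oxocin-2-yl]-2-chloro-3-[(triethylsilyl)oxy]propanal F11. Stork–Zhao olefination (Ph3PCH2I iodide, NaN(SiMe3)2, THF/hexamethylphosphoramide, −78 °C) gives (2R,3S,5E,8R)-3-bromo-5-chloro-8-[(1S,2S,3Z)-2-chloro-4-iodo-1-[(triethylsilyl)oxy]but-3-en-1-yl]-2-ethyl-3,4,7,8-tetrahydro-2H-oxocine F12. Sonogashira coupling of the vinyl iodide with 17 (PdCl2(PPh3)2, CuI, iPr2NH, THF, rt; the vinyl chloride and alkyl bromide do not react) gives 19.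

**Further compounds**
F1 | step 6 | (S)-4-benzyl-3-{2-[(4-methoxybenzyl)oxy]acetyl}oxazolidin-2-one | O=C1OC[C@H](Cc2ccccc2)N1C(=O)COCc1ccc(OC)cc1
F2 | step 6 | (S)-4-benzyl-3-[(2R,4E,7E)-5-chloro-2-[(4-methoxybenzyl)oxy]deca-4,7-dienoyl]oxazolidin-2-one | O=C1OC[C@H](Cc2ccccc2)N1C(=O)[C@H](OCc1ccc(OC)cc1)C/C=C(/Cl)C/C=C/CC
F3 | step 6 | (2R,4E,7E)-5-chloro-2-[(4-methoxybenzyl)oxy]deca-4,7-dien-1-ol | OC[C@H](OCc1ccc(OC)cc1)C/C=C(/Cl)C/C=C/CC
F4 | step 6 | (2R,4E,7E)-5-chloro-2-[(4-methoxybenzyl)oxy]deca-4,7-dienal | O=C[C@H](OCc1ccc(OC)cc1)C/C=C(/Cl)C/C=C/CC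
F5 | step 6 | (3S,4S,5R,7E,10E)-3,8-dichloro-5-[(4-methoxybenzyl)oxy]trideca-1,7,10-trien-4-ol | C=C[C@H](Cl)[C@@H](O)[C@H](OCc1ccc(OC)cc1)C/C=C(/Cl)C/C=C/CC
F6 | step 6 | triethyl{[(3S,4S,5R,7E,10E)-3,8-dichloro-5-[(4-methoxybenzyl)oxy]trideca-1,7,10-trien-4-yl]oxy}silane | C=C[C@H](Cl)[C@@H](O[Si](CC)(CC)CC)[C@H](OCc1ccc(OC)cc1)C/C=C(/Cl)C/C=C/CC
F7 | step 9 | (3S,4S,5R,7E)-3,8-dichloro-9-[(2S,3S)-3-ethyloxiran-2-yl]-4-[(triethylsilyl)oxy]nona-1,7-dien-5-ol | C=C[C@H](Cl)[C@@H](O[Si](CC)(CC)CC)[C@H](O)C/C=C(/Cl)C[C@@H]1O[C@H]1CC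
F8 | step 9 | (2R,3S,5E,8R)-5-chloro-8-[(1S,2S)-2-chloro-1-[(triethylsilyl)oxy]but-3-en-1-yl]-2-ethyl-3,4,7,8-tetrahydro-2H-oxocin-3-ol | C=C[C@H](Cl)[C@@H](O[Si](CC)(CC)CC)[C@H]1C/C=C(/Cl)C[C@H](O)[C@@H](CC)O1
F9 | step 9 | (2R,3R,5E,8R)-5-chloro-8-[(1S,2S)-2-chloro-1-[(triethylsilyl)oxy]but-3-en-1-yl]-2-ethyl-3,4,7,8-tetrahydro-2H-oxocin-3-yl 4-nitrobenzoate | C=C[C@H](Cl)[C@@H](O[Si](CC)(CC)CC)[C@H]1C/C=C(/Cl)C[C@@H](OC(=O)c2ccc(cc2)[N+](=O)[O-])[C@@H](CC)O1
F10 | step 9 | (2R,3R,5E,8R)-5-chloro-8-[(1S,2S)-2-chloro-1-[(triethylsilyl)oxy]but-3-en-1-yl]-2-ethyl-3,4,7,8-tetrahydro-2H-oxocin-3-ol | C=C[C@H](Cl)[C@@H](O[Si](CC)(CC)CC)[C@H]1C/C=C(/Cl)C[C@@H](O)[C@@H](CC)O1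
F11 | step 11 | (2R,3S)-3-[(2R,4E,7S,8R)-7-bromo-5-chloro-8-ethyl-3,6,7,8-tetrahydro-2H-oxocin-2-yl]-2-chloro-3-[(triethylsilyl)oxy]propanal | O=C[C@H](Cl)[C@@H](O[Si](CC)(CC)CC)[C@H]1C/C=C(/Cl)C[C@H](Br)[C@@H](CC)O1
F12 | step 11 | (2R,3S,5E,8R)-3-bromo-5-chloro-8-[(1S,2S,3Z)-2-chloro-4-iodo-1-[(triethylsilyl)oxy]but-3-en-1-yl]-2-ethyl-3,4,7,8-tetrahydro-2H-oxocine | I/C=C\[C@H](Cl)[C@@H](O[Si](CC)(CC)CC)[C@H]1C/C=C(/Cl)C[C@H](Br)[C@@H](CC)O1
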